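Ring C (O1–C2–C3–C4–C4a–C8a) of the O-benzyl (2S)-flavanone is traced back to the five-membered ring of a racemic 2-aryl-2-(iodomethyl)benzofuran-3(2H)-one. The exocyclic CH2 becomes C3 through a radical 1,2-acyl shift run inside a flavin-dependent ene-reductase under light.
Enabling feature: C2 carries both the ring oxygen O1 and ring B and lies beta to the C4 carbonyl. The C2 radical is therefore benzylic and alpha-oxygenated, which drives the acyl shift and erases the racemic quaternary centre. It also sits where an ene-reductase delivers hydrogen to the beta carbon of a bound enone, which sets 2S.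
The iodide comes from a 2-arylbenzofuran-3(2H)-one by C2 iodomethylation and chelation-controlled loss of the peri methyl group. In ring A the acyl-bearing carbon C4a is flanked by the oxygenated carbons C5 and C8a, so a locally symmetric pentamethoxyphenyl ketone suffices: one ortho OMe becomes O1, the other the 5-OH.
The 2-arylbenzofuranone comes from a deoxybenzoin (enolate iodination, demethylative 5-exo-tet closure), which is made by palladium-catalysed alpha-arylation of pentamethoxyacetophenone with O-benzyl-2-bromo-3-methoxyphenol.
Order of rings: rings A and B are bought, the five-membered O-heterocycle is closed in step 4, it is enlarged to the six-membered ring C in step 7, and hydrogenolysis ends the route.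

Key step: step 7

Remark: the given SMILES encodes (2S) (O1 > C1' > C3 > H); pentamethoxybenzene and 2-bromo-3-methoxyphenol are taken as catalogue chemicals; racemic compounds are written without stereo marks.

Step 1
Reactants: 1 pentamethoxybenzene
Product: 4 1-(2,3,4,5,6-pentamethoxyphenyl)ethan-1-one, via aryllithium 2 (not isolated), via tetrahedral lithium adduct 3 (not isolated)
Conditions: n-BuLi (1.1 equiv), THF, 0 °C; then MeC(O)N(OMe)Me, −78 °C to rt; H2O
Reagents that add atoms: N-methoxy-N-methylacetamide, CC(=O)N(C)OC
Why: Directed ortho-metalation at the only ring C–H, which is flanked by two methoxy groups, is followed by Weinreb ketone synthesis, in which the chelated tetrahedral adduct prevents over-addition.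

Step 2
Reactants: 5 2-bromo-3-methoxyphenol
Product: 6 1-(benzyloxy)-2-bromo-3-methoxybenzene
Conditions: BnBr, K2CO3, DMF, rt
Reagents that add atoms: benzyl bromide, BrCc1ccccc1
Why: Williamson ether synthesis on the phenoxide masks the future 2'-OH with a group that leaves only in the neutral final hydrogenolysis.

Step 3
Reactants: 4 1-(2,3,4,5,6-pentamethoxyphenyl)ethan-1-one; 6 1-(benzyloxy)-2-bromo-3-methoxybenzene
Product: 7 2-[2-(benzyloxy)-6-methoxyphenyl]-1-(2,3,4,5,6-pentamethoxyphenyl)ethan-1-one
Conditions: Pd2(dba)3 (2 mol%), XPhos (8 mol%), NaOt-Bu, toluene, 80 °C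
Reagents that add atoms: none
Why: In this Buchwald–Hartwig type palladium-catalysed alpha-arylation of a methyl ketone enolate, a bulky electron-rich phosphine allows oxidative addition and reductive elimination with the di-ortho-substituted bromide, and the bulk of the product stops a second arylation.

Step 4
Reactants: 7 2-[2-(benzyloxy)-6-methoxyphenyl]-1-(2,3,4,5,6-pentamethoxyphenyl)ethan-1-one
Product: 10 rac-2-[2-(benzyloxy)-6-methoxyphenyl]-4,5,6,7-tetramethoxy-1-benzofuran-3(2H)-one, via potassium enolate 8 (not isolated), via alpha-iodo ketone 9 (not isolated)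
Conditions: KHMDS (1.05 equiv), THF, −78 °C; I2 (1.0 equiv), −78 °C to rt; then 50 °C
Reagents that add atoms: none
Why: Enolate iodination gives a doubly activated benzylic alpha-iodo ketone that one of the two equivalent ortho-methoxy oxygens of ring A displaces 5-exo-tet, and iodide then demethylates the oxonium ion (demethylative cycloetherification known for ortho-methoxyaryl alpha-halo ketones), so C2 is formed as the racemate.

Step 5
Reactants: 10 rac-2-[2-(benzyloxy)-6-methoxyphenyl]-4,5,6,7-tetramethoxy-1-benzofuran-3(2H)-one
Product: 12 rac-2-[2-(benzyloxy)-6-methoxyphenyl]-2-(iodomethyl)-4,5,6,7-tetramethoxy-1-benzofuran-3(2H)-one, via sodium benzofuran-3-olate 11 (not isolated)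
Conditions: NaH, DMF, 0 °C, argon; CH2I2 (5 equiv), rt, dark
Reagents that add atoms: diiodomethane, ICI
Why: C-alkylation of the enolate with excess diiodomethane is the standard entry to Dowd–Beckwith substrates, should be favoured over O-alkylation because the enolate oxygen is shielded by the peri 4-methoxy group, and gives the quaternary centre as the racemate, which is all the key step needs.

Step 6
Reactants: 12 rac-2-[2-(benzyloxy)-6-methoxyphenyl]-2-(iodomethyl)-4,5,6,7-tetramethoxy-1-benzofuran-3(2H)-one
Product: 14 rac-2-[2-(benzyloxy)-6-methoxyphenyl]-4-hydroxy-2-(iodomethyl)-5,6,7-trimethoxy-1-benzofuran-3(2H)-one, via dichloroboron chelate 13 (not isolated)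
Conditions: BCl3 (1.2 equiv), CH2Cl2, −78 to −20 °C; then H2O
Reagents that add atoms: none
Why: In this chelation-controlled aryl methyl ether cleavage, BCl3 binds the C3 carbonyl and the peri 4-methoxy oxygen in a six-membered chelate, so only that methyl group should be lost at low temperature while the remote benzyl ether, the other methoxy groups and the neopentyl iodide remain.

Step 7
Reactants: 14 rac-2-[2-(benzyloxy)-6-methoxyphenyl]-4-hydroxy-2-(iodomethyl)-5,6,7-trimethoxy-1-benzofuran-3(2H)-one
Product: 15 (2S)-2-[2-(benzyloxy)-6-methoxyphenyl]-5-hydroxy-6,7,8-trimethoxy-2,3-dihydro-4H-chromen-4-one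
Conditions: flavin-dependent ene-reductase (Old Yellow Enzyme family, (S)-selective variant from a screening panel, GluER T36A as first entry), NADP+ (cat), glucose dehydrogenase, D-glucose, K2HPO4/KH2PO4 buffer pH 7.0, DMSO (15 vol%), cyan LEDs (about 500 nm), N2, 25 °C
Reagents that add atoms: none
Why: Proposed new method: under cyan light the charge-transfer complex between the reduced flavin of the ene-reductase and the C–I bond of 14 passes on one electron, iodide leaves, and either enantiomer of 14 gives a primary neopentyl-type radical. This radical adds 3-exo-trig to the C3 carbonyl carbon, which the hydrogen bond from the 4-OH makes more electrophilic, and the transient cyclopropyloxyl radical cleaves the endocyclic C2–C3 bond, so the exocyclic CH2 is inserted and the five-membered furanone ring becomes the six-membered pyranone ring (no other ring is closed). The driving force is the change from a primary radical to the planar C2 radical, which is benzylic to ring B and alpha to O1, together with loss of the crowded quaternary centre. The closest known reaction types are the tin hydride Dowd–Beckwith one-carbon ring expansion of 2-(halomethyl)cycloalkanones and the ene-reductase photoreduction of unactivated alkyl iodides that ends in enantioselective hydrogen atom transfer. The only new stereocentre, C2, is set by hydrogen atom transfer from N5–H of the flavin semiquinone, because the His/Asn pair should bind C4=O as it binds a native enone and so place the beta carbon C2 over N5 with one face exposed, which lets both enantiomers of 14 converge on the (2S) product. The step needs the acyl shift to outrun premature hydrogen transfer, the intrinsically much slower 1,2-aryl shift of ring B and beta-scission of the C2–O1 bond, and this is secured by the short 3-exo path to a hydrogen-bond-activated aryl ketone, by the stabilised product radical and by the single hydrogen donor held in the active site.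

Step 8
Reactants: 15 (2S)-2-[2-(benzyloxy)-6-methoxyphenyl]-5-hydroxy-6,7,8-trimethoxy-2,3-dihydro-4H-chromen-4-one
Product: 16 (2S)-5-hydroxy-2-(2-hydroxy-6-methoxyphenyl)-6,7,8-trimethoxy-2,3-dihydro-4H-chromen-4-one (target)
Conditions: H2 (1 atm), Pd/C (10 wt%), EtOAc, rt; neutral work-up
Reagents that add atoms: none
Why: Catalytic hydrogenolysis of the aryl benzyl ether runs under neutral conditions and so avoids the acid- or base-induced opening to the chalcone or the ortho-quinone methide that would racemise C2.

Compound list
1 | pentamethoxybenzene | COc1cc(OC)c(OC)c(OC)c1OC | starting material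
2 | (2,3,4,5,6-pentamethoxyphenyl)lithium | [Li]c1c(OC)c(OC)c(OC)c(OC)c1OC | intermediate
3 | lithium 1-[methoxy(methyl)amino]-1-(2,3,4,5,6-pentamethoxyphenyl)ethan-1-olate | [Li+].[O-]C(C)(N(C)OC)c1c(OC)c(OC)c(OC)c(OC)c1OC | intermediate
4 | 1-(2,3,4,5,6-pentamethoxyphenyl)ethan-1-one | CC(=O)c1c(OC)c(OC)c(OC)c(OC)c1OC | intermediate
5 | 2-bromo-3-methoxyphenol | COc1cccc(O)c1Br | starting material
6 | 1-(benzyloxy)-2-bromo-3-methoxybenzene | COc1cccc(OCc2ccccc2)c1Br | intermediate
7 | 2-[2-(benzyloxy)-6-methoxyphenyl]-1-(2,3,4,5,6-pentamethoxyphenyl)ethan-1-one | COc1cccc(OCc2ccccc2)c1CC(=O)c1c(OC)c(OC)c(OC)c(OC)c1OC | intermediate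
8 | potassium enolate of 7 (double-bond geometry not defined) | [K+].[O-]C(=Cc1c(OC)cccc1OCc1ccccc1)c1c(OC)c(OC)c(OC)c(OC)c1OC | intermediate
9 | rac-2-[2-(benzyloxy)-6-methoxyphenyl]-2-iodo-1-(2,3,4,5,6-pentamethoxyphenyl)ethan-1-one | COc1cccc(OCc2ccccc2)c1C(I)C(=O)c1c(OC)c(OC)c(OC)c(OC)c1OC | intermediate
10 | rac-2-[2-(benzyloxy)-6-methoxyphenyl]-4,5,6,7-tetramethoxy-1-benzofuran-3(2H)-one | COc1cccc(OCc2ccccc2)c1C1Oc2c(OC)c(OC)c(OC)c(OC)c2C1=O | intermediate
11 | sodium 2-[2-(benzyloxy)-6-methoxyphenyl]-4,5,6,7-tetramethoxy-1-benzofuran-3-olate | [Na+].[O-]c1c(-c2c(OC)cccc2OCc2ccccc2)oc2c(OC)c(OC)c(OC)c(OC)c12 | intermediate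
12 | rac-2-[2-(benzyloxy)-6-methoxyphenyl]-2-(iodomethyl)-4,5,6,7-tetramethoxy-1-benzofuran-3(2H)-one | COc1cccc(OCc2ccccc2)c1C1(CI)Oc2c(OC)c(OC)c(OC)c(OC)c2C1=O | intermediate
13 | rac-4-O-dichloroboryl derivative of 14 (boron chelated to the C3 carbonyl) | COc1cccc(OCc2ccccc2)c1C1(CI)Oc2c(OC)c(OC)c(OC)c(OB(Cl)Cl)c2C1=O | intermediate
14 | rac-2-[2-(benzyloxy)-6-methoxyphenyl]-4-hydroxy-2-(iodomethyl)-5,6,7-trimethoxy-1-benzofuran-3(2H)-one | COc1cccc(OCc2ccccc2)c1C1(CI)Oc2c(OC)c(OC)c(OC)c(O)c2C1=O | intermediate
15 | (2S)-2-[2-(benzyloxy)-6-methoxyphenyl]-5-hydroxy-6,7,8-trimethoxy-2,3-dihydro-4H-chromen-4-one | COc1cccc(OCc2ccccc2)c1[C@@H]1CC(=O)c2c(O)c(OC)c(OC)c(OC)c2O1 | intermediate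
16 | (2S)-5-hydroxy-2-(2-hydroxy-6-methoxyphenyl)-6,7,8-trimethoxy-2,3-dihydro-4H-chromen-4-one | COc1cccc(O)c1[C@@H]1CC(=O)c2c(O)c(OC)c(OC)c(OC)c2O1 | target

Total step count: 8. Longest linear sequence: 7 (steps 1, 3, 4, 5, 6, 7, 8).

Steps most likely to fail

Step 7. The bulky substrate may bind poorly or in an unproductive pose. Hydrogen transfer to the primary radical may outrun the acyl shift. The hydrogen transfer to the C2 radical may show poor facial selectivity. Photoreduction of the aryl ketone may cleave the C2–O1 bond. The fallback sets out from 14. The ring expansion is run as the classical tin hydride chain reaction (Bu3SnH added slowly, AIBN, toluene, 80 °C) and should give the racemic O-benzyl flavanone F1. This is resolved by kinetic resolution through Noyori-type asymmetric transfer hydrogenation, a method established for racemic flavanones (RuCl(p-cymene)(TsDPEN) in the enantiomeric form that reduces the (2R)-ketone faster, HCO2H/Et3N, rt). The (2R)-enantiomer is carried on to the cis-(2R,4R)-flavan-4-ol F2. The untouched (2S)-ketone is separated by chromatography, and the route is rejoined at 15.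

Step 5. The ambident enolate may be alkylated at oxygen. Attack at C2 may be sluggish between the two ortho substituents of ring B. The enolate may be autoxidised at C2. The fallback sets out from 10 and replaces the substitution by a carbonyl addition. A base-catalysed aldol reaction with formaldehyde (aqueous HCHO, catalytic K2CO3, THF), in which attack through oxygen is reversible and only attack through carbon accumulates, should give the hydroxymethyl ketone F3. Appel-type deoxyiodination (PPh3, I2, imidazole, toluene, 80 °C) then comes back to the route at 12.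

Step 3. Oxidative addition and reductive elimination at the di-ortho-alkoxy bromide may be slow, which would lead to hydrodebromination and self-condensation of the ketone. The fallback makes the bond by carbonyl addition instead of cross-coupling and sets out from 4 and 6. Riley oxidation of 4 (SeO2, dioxane/H2O, reflux) should give the arylglyoxal F4. Bromine–lithium exchange on 6 (n-BuLi, THF, −78 °C) gives the aryllithium F5, which adds to the aldehyde carbon of F4 to give the benzoin F6. Acid-catalysed ionisation of the benzylic carbinol (TsOH, toluene, 80 °C) and capture by an ortho methoxy oxygen with loss of methanol closes the furanone ring. The route is rejoined at 10, so 7, 8 and 9 are bypassed.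

Further compounds
F1 | step 7 | rac-2-[2-(benzyloxy)-6-methoxyphenyl]-5-hydroxy-6,7,8-trimethoxy-2,3-dihydro-4H-chromen-4-one | COc1cccc(OCc2ccccc2)c1C1CC(=O)c2c(O)c(OC)c(OC)c(OC)c2O1
F2 | step 7 | (2R,4R)-2-[2-(benzyloxy)-6-methoxyphenyl]-6,7,8-trimethoxy-3,4-dihydro-2H-chromene-4,5-diol | COc1cccc(OCc2ccccc2)c1[C@H]1C[C@@H](O)c2c(O)c(OC)c(OC)c(OC)c2O1
F3 | step 5 | rac-2-[2-(benzyloxy)-6-methoxyphenyl]-2-(hydroxymethyl)-4,5,6,7-tetramethoxy-1-benzofuran-3(2H)-one | COc1cccc(OCc2ccccc2)c1C1(CO)Oc2c(OC)c(OC)c(OC)c(OC)c2C1=O
F4 | step 3 | 2-oxo-2-(2,3,4,5,6-pentamethoxyphenyl)acetaldehyde | O=CC(=O)c1c(OC)c(OC)c(OC)c(OC)c1OC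
F5 | step 3 | [2-(benzyloxy)-6-methoxyphenyl]lithium | [Li]c1c(OC)cccc1OCc1ccccc1
F6 | step 3 | rac-2-[2-(benzyloxy)-6-methoxyphenyl]-2-hydroxy-1-(2,3,4,5,6-pentamethoxyphenyl)ethan-1-one | COc1cccc(OCc2ccccc2)c1C(O)C(=O)c1c(OC)c(OC)c(OC)c(OC)c1OC
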